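C1 is the quaternary, CH3-bearing fusion carbon. The five-membered ring is C1, C2, C3, C4 (C(OH)i-Pr), C5 (fusion CH). The seven-membered ring is C1, C5, C6 (CHOCOAr), C7, C8 (C(OH)CH3), C9 (CHOH), C10. β is the face of the C1 methyl group.
Retrosynthetic cuts, in order: the O6–acyl bond; the C8–OH and C9–OH bonds (trans-diol → 8α,9α-epoxide → C8=C9 → conjugated C7=C8 enone of a C6 ketone); C4–C5; C1–C2; one carbon of the seven-membered ring, back to 3-methylcyclohexenone.
Enabling feature: carbinol carbon C4 is 1,5 to C5 within the five-membered ring. C5 lies between the C6 carbonyl carbon and the hydrogen-free quaternary C1 of the seven-membered ring. A metal carbene at C5 therefore has one reachable, oxygen-activated C–H bond, that of a secondary C4 silyl ether in a chain on C1.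
Forward order: the seven-membered ring is made first by one-carbon ring expansion to a symmetrical dienone. The chain is joined at C1 by conjugate addition, the diazo group is placed at C5, and C–H insertion closes the five-membered ring. C6, the ester and the C8/C9 diol follow.
Stereochemistry: C4 comes from asymmetric hydrogenation and passes through the insertion with retention. C1 comes from a chiral copper catalyst and C5 from equilibration to the trans fusion. C6 comes from electron-transfer reduction to the equatorial alcohol, C9 from α-face epoxidation and C8 from inversion on hydrolysis.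

Key step: step 11

Assumption: the copper–carbene catalyst in step 9 is taken to induce in the sense of the (S)-tert-leucinol-derived salt written there; if a trial run shows the opposite sense, its enantiomer is used and nothing else changes.

Step 1
Reactants: 1 methyl 4-methyl-3-oxopentanoate
Product: 2 methyl (3R)-3-hydroxy-4-methylpentanoate
Conditions: H2 (50 atm), RuCl2[(S)-BINAP] (0.1 mol %), MeOH, 50 °C
Reagents that add atoms: none
Why: Noyori asymmetric hydrogenation of a β-keto ester, in which the ketone chelated to ruthenium through the ester carbonyl is reduced on the face left open by the (S)-diphosphine, which for an isopropyl ketone corresponds to the (R)-carbinol that becomes C4.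

Step 2
Reactants: 2 methyl (3R)-3-hydroxy-4-methylpentanoate
Product: 3 methyl (3R)-3-(tert-butyldimethylsilyloxy)-4-methylpentanoate
Conditions: TBSCl, imidazole, DMF, rt
Reagents that add atoms: tert-butyldimethylsilyl chloride, CC(C)(C)[Si](C)(C)Cl
Why: Imidazole-promoted silylation of a secondary alcohol, a protection that leaves the carbinol centre untouched and supplies the electron-releasing ether oxygen needed later at C4.

Step 3
Reactants: 3 methyl (3R)-3-(tert-butyldimethylsilyloxy)-4-methylpentanoate
Product: 4 (3R)-3-(tert-butyldimethylsilyloxy)-4-methylpentan-1-ol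
Conditions: LiAlH4, Et2O, 0 °C
Reagents that add atoms: none
Why: Hydride reduction of an ester to the primary alcohol, to which the hindered secondary silyl ether is inert at this temperature.

Step 4
Reactants: 4 (3R)-3-(tert-butyldimethylsilyloxy)-4-methylpentan-1-ol
Product: 5 (3R)-1-bromo-3-(tert-butyldimethylsilyloxy)-4-methylpentane
Conditions: CBr4, PPh3, CH2Cl2, 0 °C
Reagents that add atoms: carbon tetrabromide, BrC(Br)(Br)Br
Why: Appel reaction, an SN2 displacement of the activated primary oxygen by bromide under neutral conditions that spare the silyl ether and the remote stereocentre.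

Step 5
Reactants: 6 3-methylcyclohex-2-en-1-one
Product: 8 3,6-dimethylcyclohex-2-en-1-one (racemic), via lithium cross-conjugated dienolate 7 (not isolated)
Conditions: LDA, THF, −78 °C; MeI, −78 to 0 °C
Reagents that add atoms: iodomethane, CI
Why: Kinetic α′-alkylation of a cyclohexenone, in which the amide base removes a C6 hydrogen rather than a γ-hydrogen and the cross-conjugated enolate is methylated on carbon, the new stereocentre being of no consequence because it becomes sp2 again in the next step.

Step 6
Reactants: 8 3,6-dimethylcyclohex-2-en-1-one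
Product: 10 (2,5-dimethylcyclohexa-1,5-dien-1-yl)oxytrimethylsilane, via lithium dienolate 9 (not isolated)
Conditions: LDA, THF, −78 °C; TMSCl, −78 °C to rt
Reagents that add atoms: chlorotrimethylsilane, C[Si](C)(C)Cl
Why: Kinetic enolisation at the one remaining α′ hydrogen followed by O-silylation, a standard regiospecific silyl enol ether synthesis that gives the 2-silyloxy diene.

Step 7
Reactants: 10 (2,5-dimethylcyclohexa-1,5-dien-1-yl)oxytrimethylsilane
Product: 11 (3,6-dimethylbicyclo[4.1.0]hept-2-en-1-yl)oxytrimethylsilane (racemic)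
Conditions: Et2Zn, CH2I2 (one carbenoid equivalent), Et2O, 0 °C to rt
Reagents that add atoms: diiodomethane, ICI
Why: Simmons–Smith cyclopropanation in the Furukawa variant, in which the electrophilic zinc carbenoid picks the more electron-rich silyloxy-substituted double bond of the diene.

Step 8
Reactants: 11 (3,6-dimethylbicyclo[4.1.0]hept-2-en-1-yl)oxytrimethylsilane
Product: 13 3,6-dimethylcyclohepta-2,6-dien-1-one, via chloro ketone 12 (not isolated)
Conditions: FeCl3, DMF, 0 °C to rt; then NaOAc, MeOH, reflux
Reagents that add atoms: none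
Why: FeCl3-mediated one-carbon ring expansion of a silyloxycyclopropane, in which the internal cyclopropane bond is cleaved oxidatively towards the tertiary carbon, that carbon is chlorinated, and acetate then eliminates HCl from the β-chloro ketone to give the symmetrical cross-conjugated dienone.

Step 9
Reactants: 5 (3R)-1-bromo-3-(tert-butyldimethylsilyloxy)-4-methylpentane; 13 3,6-dimethylcyclohepta-2,6-dien-1-one
Product: 16 (6S)-6-[(3R)-3-(tert-butyldimethylsilyloxy)-4-methylpentyl]-3,6-dimethylcyclohept-2-en-1-one, via Grignard reagent 14 (not isolated), via magnesium dienolate 15 (not isolated)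
Conditions: 5, Mg, Et2O, reflux; solution of 14 added to 13, Cu(OTf)2 (3 mol %), 1-[(2S)-1-hydroxy-3,3-dimethylbutan-2-yl]-3-(2,4,6-trimethylphenyl)-4,5-dihydroimidazolium hexafluorophosphate (4 mol %), Et2O, −30 °C; aq NH4Cl
Reagents that add atoms: none
Why: Copper-catalysed asymmetric conjugate addition of a Grignard reagent to a β-methyl cyclic enone under N-heterocyclic carbene ligation, in which the two enone halves of 13 are equivalent, the chiral copper complex selects the face of the β-carbon and so sets quaternary C1 independently of the remote carbinol centre, and the resulting dienolate cannot accept a second equivalent.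

Step 10
Reactants: 16 (6S)-6-[(3R)-3-(tert-butyldimethylsilyloxy)-4-methylpentyl]-3,6-dimethylcyclohept-2-en-1-one
Product: 19 (6S)-7-diazo-6-[(3R)-3-(tert-butyldimethylsilyloxy)-4-methylpentyl]-3,6-dimethylcyclohept-2-en-1-one, via lithium enolate 17 (not isolated), via trifluoroacetyl ketone 18 (not isolated)
Conditions: LiHMDS, THF, −78 °C; CF3CO2CH2CF3, −78 °C; aq HCl wash; MsN3, Et3N, H2O, MeCN, rt
Reagents that add atoms: methanesulfonyl azide, CS(=O)(=O)N=[N+]=[N-]
Why: Detrifluoroacetylative diazo transfer, in which kinetic deprotonation of the enone occurs at its only α′ position (C5), trifluoroacetylation activates this hindered methylene, and the sulfonyl azide then delivers N2 with loss of the trifluoroacetyl group while both stereocentres stay untouched.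

Step 11
Reactants: 19 (6S)-7-diazo-6-[(3R)-3-(tert-butyldimethylsilyloxy)-4-methylpentyl]-3,6-dimethylcyclohept-2-en-1-one
Product: 22 (3R,3aR,8aS)-3-(tert-butyldimethylsilyloxy)-3-isopropyl-6,8a-dimethyl-2,3,3a,7,8,8a-hexahydroazulen-4(1H)-one (trans-fused; C1 methyl β; H5 α; OTBS β; isopropyl α), via rhodium carbenoid 20 (not isolated), via cis-fused C5 epimer 21 (not isolated)
Conditions: Rh2(OAc)4 (1 mol %), CH2Cl2, 40 °C, slow addition of 19; evaporation; K2CO3, MeOH, rt
Reagents that add atoms: none
Why: Rh2(OAc)4 expels N2 from 19 to give the electrophilic carbenoid 20 at C5, whose vacant orbital takes up the C4–H bond in a concerted three-centre, hydride-like transition state that forms C4–C5 and C5–H together and releases the catalyst. The closest known reaction type is the intramolecular 1,5 C–H insertion of α-diazo ketones into C–H bonds next to ether or silyl ether oxygen. The five-membered ring (C1, C2, C3, C4, C5) closes onto the existing seven-membered ring by 1,5-insertion through a five-membered cyclic transition state, and no other ring is formed. C4 is controlled by the (R)-carbinol centre of the chain, because insertion proceeds with retention, C5 taking the place of hydrogen and the oxygen ending on the face of the C1 methyl group. C5 is expected to be set first by approach of the pseudo-axial chain (cis fusion, 21) and is then corrected by K2CO3/MeOH equilibration through the C5 enolate to the trans fusion of 22, where the isopropyl group leaves the concave face and lies next to H5 instead of C6. The step needs site and chemoselectivity over 1,2-shift, four- and six-membered insertion, cyclopropanation and ylide formation, and the substrate secures it: quaternary C1 offers no migrating hydrogen, C4–H is the only C–H bond in a 1,5 relation and is activated by oxygen, the conjugated C7=C8 bond is out of reach inside the ring, and the bulky silyl group keeps the oxygen lone pairs off the carbene carbon.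

Step 12
Reactants: 22 trans-fused conjugated enone
Product: 24 (3R,3aR,8aR)-3-(tert-butyldimethylsilyloxy)-3-isopropyl-6,8a-dimethyl-2,3,3a,5,8,8a-hexahydroazulen-4(1H)-one (C8=C9 ketone), via potassium dienolate 23 (not isolated)
Conditions: KHMDS, THF, −78 to −40 °C; cannulation into AcOH/THF, −78 °C; cold aqueous work-up, used crude
Reagents that add atoms: none
Why: Deconjugative protonation of an extended dienolate, in which the bulky amide base cannot reach H5 (flanked by C1 and C4 and screened by the isopropyl group) and removes the ring γ-hydrogen at C9 that lies parallel to the π system, and kinetic protonation at the α-carbon C7 then leaves C8=C9 out of conjugation without touching C5 or the β-silyloxy group.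

Step 13
Reactants: 24 C8=C9 ketone
Product: 25 (3R,3aS,4S,8aR)-3-(tert-butyldimethylsilyloxy)-3-isopropyl-6,8a-dimethyl-1,2,3,3a,4,5,8,8a-octahydroazulen-4-ol (6α-alcohol)
Conditions: SmI2, H2O, Et3N, THF, 0 °C
Reagents that add atoms: none
Why: Electron-transfer ketone reduction of the dissolving-metal type, which is fast enough to outrun reconjugation and is expected to place the oxygen in the more stable equatorial 6α position and H6 on the β face, because a 6β-oxygen would be 1,3-diaxial to the C1 methyl group, while the isolated alkene and the silyl ether are inert.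

Step 14
Reactants: 26 4-hydroxybenzoic acid
Product: 28 4-(tert-butyldimethylsilyloxy)benzoic acid, via silyl ester 27 (not isolated)
Conditions: TBSCl (2.2 equiv), imidazole, DMF, rt; then AcOH/THF/H2O, rt
Reagents that add atoms: tert-butyldimethylsilyl chloride, CC(C)(C)[Si](C)(C)Cl
Why: Exhaustive silylation followed by selective solvolysis of the labile silyl ester, a standard way to mask a phenol next to a free carboxylic acid.

Step 15
Reactants: 25 6α-alcohol; 28 4-(tert-butyldimethylsilyloxy)benzoic acid
Product: 29 (1R,4R,5S,6S)-4-(tert-butyldimethylsilyloxy)dauc-8-en-6-yl 4-(tert-butyldimethylsilyloxy)benzoate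
Conditions: DCC, DMAP, CH2Cl2, rt
Reagents that add atoms: none
Why: Steglich esterification, in which the only free hydroxyl group, the equatorial secondary O6, is acylated through the acylpyridinium species with retention at C6.

Step 16
Reactants: 29 silyl-protected C8=C9 ester
Product: 30 (1R,4R,5S,6S,8R,9S)-8,9-epoxide of 29 (oxygen α; H9 and C8 methyl β)
Conditions: mCPBA, CH2Cl2, 0 °C
Reagents that add atoms: 3-chloroperoxybenzoic acid, O=C(OO)c1cccc(Cl)c1
Why: Prilezhaev epoxidation of the only alkene, expected on the α face because the axial C1 methyl group overhangs C9 and C10 on the β face whereas the α face carries only hydrogens and the equatorial ester.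

Step 17
Reactants: 30 8α,9α-epoxide
Product: 31 (1R,4R,5S,6S,8S,9S)-4-(tert-butyldimethylsilyloxy)-8,9-dihydroxydaucan-6-yl 4-(tert-butyldimethylsilyloxy)benzoate (8β-OH; 9α-OH)
Conditions: HClO4 (cat), THF/H2O, 0 °C
Reagents that add atoms: water, O
Why: Acid-catalysed hydrolysis of a trisubstituted epoxide with borderline SN2 character, in which water attacks the protonated oxirane at tertiary C8, the carbon best able to carry positive charge, from the β face with inversion while the C9–O bond stays α, giving the trans-diol.

Step 18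
Reactants: 31 bis-silyl trans-diol
Product: 32 (3R,3aS,4S,6S,7S,8aR)-3,6,7-trihydroxy-3-isopropyl-6,8a-dimethyldecahydroazulen-4-yl 4-hydroxybenzoate (target)
Conditions: aq HF (48 %), MeCN, 0 °C to rt
Reagents that add atoms: none
Why: Fluoride-driven desilylation under mildly acidic conditions, which cleaves the aryl and the hindered tertiary silyl ether at silicon and therefore touches neither the ester nor any stereocentre.

Compound list
1 | methyl 4-methyl-3-oxopentanoate | COC(=O)CC(=O)C(C)C | starting material
2 | methyl (3R)-3-hydroxy-4-methylpentanoate | CC(C)[C@H](O)CC(=O)OC | intermediate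
3 | methyl (3R)-3-(tert-butyldimethylsilyloxy)-4-methylpentanoate | CC(C)[C@H](O[Si](C)(C)C(C)(C)C)CC(=O)OC | intermediate
4 | (3R)-3-(tert-butyldimethylsilyloxy)-4-methylpentan-1-ol | CC(C)[C@H](O[Si](C)(C)C(C)(C)C)CCO | intermediate
5 | (3R)-1-bromo-3-(tert-butyldimethylsilyloxy)-4-methylpentane | CC(C)[C@H](O[Si](C)(C)C(C)(C)C)CCBr | intermediate
6 | 3-methylcyclohex-2-en-1-one | CC1=CC(=O)CCC1 | starting material
7 | lithium 5-methylcyclohexa-1,5-dien-1-olate | [Li+].[O-]C1=CCCC(C)=C1 | intermediate (not isolated)
8 | 3,6-dimethylcyclohex-2-en-1-one (racemic) | CC1CCC(C)=CC1=O | intermediate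
9 | lithium 2,5-dimethylcyclohexa-1,5-dien-1-olate | [Li+].[O-]C1=C(C)CCC(C)=C1 | intermediate (not isolated)
10 | (2,5-dimethylcyclohexa-1,5-dien-1-yl)oxytrimethylsilane | CC1=C(O[Si](C)(C)C)C=C(C)CC1 | intermediate
11 | (3,6-dimethylbicyclo[4.1.0]hept-2-en-1-yl)oxytrimethylsilane (racemic) | CC1=CC2(O[Si](C)(C)C)CC2(C)CC1 | intermediate
12 | 6-chloro-3,6-dimethylcyclohept-2-en-1-one (racemic) | CC1=CC(=O)CC(C)(Cl)CC1 | intermediate (not isolated)
13 | 3,6-dimethylcyclohepta-2,6-dien-1-one | CC1=CC(=O)C=C(C)CC1 | intermediate
14 | [(3R)-3-(tert-butyldimethylsilyloxy)-4-methylpentyl]magnesium bromide | CC(C)[C@H](O[Si](C)(C)C(C)(C)C)CC[Mg]Br | intermediate (not isolated)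
15 | bromomagnesium C5=C6 dienolate of 16 | CC(C)[C@H](O[Si](C)(C)C(C)(C)C)CC[C@]1(C)CCC(C)=CC(O[Mg]Br)=C1 | intermediate (not isolated)
16 | (6S)-6-[(3R)-3-(tert-butyldimethylsilyloxy)-4-methylpentyl]-3,6-dimethylcyclohept-2-en-1-one | CC(C)[C@H](O[Si](C)(C)C(C)(C)C)CC[C@]1(C)CCC(C)=CC(=O)C1 | intermediate
17 | lithium C5=C6 enolate of 16 | CC(C)[C@H](O[Si](C)(C)C(C)(C)C)CC[C@]1(C)CCC(C)=CC([O-])=C1.[Li+] | intermediate (not isolated)
18 | 7-trifluoroacetyl derivative of 16 (enolisable, C7 undefined) | CC(C)[C@H](O[Si](C)(C)C(C)(C)C)CC[C@]1(C)CCC(C)=CC(=O)C1C(=O)C(F)(F)F | intermediate (not isolated)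
19 | (6S)-7-diazo-6-[(3R)-3-(tert-butyldimethylsilyloxy)-4-methylpentyl]-3,6-dimethylcyclohept-2-en-1-one | CC(C)[C@H](O[Si](C)(C)C(C)(C)C)CC[C@]1(C)CCC(C)=CC(=O)C1=[N+]=[N-] | intermediate
20 | C5 carbenoid of 19 on the Rh2(OAc)4 core (written in ionic form) | CC(C)[C@H](O[Si](C)(C)C(C)(C)C)CC[C@]1(C)CCC(C)=CC(=O)C1=[Rh+2].[Rh+2].CC(=O)[O-].CC(=O)[O-].CC(=O)[O-].CC(=O)[O-] | intermediate (not isolated)
21 | (3R,3aS,8aS)-3-(tert-butyldimethylsilyloxy)-3-isopropyl-6,8a-dimethyl-2,3,3a,7,8,8a-hexahydroazulen-4(1H)-one (cis-fused) | CC(C)[C@]1(O[Si](C)(C)C(C)(C)C)CC[C@]2(C)CCC(C)=CC(=O)[C@@H]21 | intermediate (not isolated)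
22 | (3R,3aR,8aS)-3-(tert-butyldimethylsilyloxy)-3-isopropyl-6,8a-dimethyl-2,3,3a,7,8,8a-hexahydroazulen-4(1H)-one (trans-fused) | CC(C)[C@]1(O[Si](C)(C)C(C)(C)C)CC[C@]2(C)CCC(C)=CC(=O)[C@H]21 | intermediate
23 | potassium C6=C7–C8=C9 dienolate of 22 | CC(C)[C@]1(O[Si](C)(C)C(C)(C)C)CC[C@]2(C)CC=C(C)C=C([O-])[C@H]21.[K+] | intermediate (not isolated)
24 | (3R,3aR,8aR)-3-(tert-butyldimethylsilyloxy)-3-isopropyl-6,8a-dimethyl-2,3,3a,5,8,8a-hexahydroazulen-4(1H)-one | CC(C)[C@]1(O[Si](C)(C)C(C)(C)C)CC[C@]2(C)CC=C(C)CC(=O)[C@H]21 | intermediate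
25 | (3R,3aS,4S,8aR)-3-(tert-butyldimethylsilyloxy)-3-isopropyl-6,8a-dimethyl-1,2,3,3a,4,5,8,8a-octahydroazulen-4-ol | CC(C)[C@]1(O[Si](C)(C)C(C)(C)C)CC[C@]2(C)CC=C(C)C[C@H](O)[C@H]21 | intermediate
26 | 4-hydroxybenzoic acid | O=C(O)c1ccc(O)cc1 | starting material
27 | tert-butyldimethylsilyl 4-(tert-butyldimethylsilyloxy)benzoate | CC(C)(C)[Si](C)(C)OC(=O)c1ccc(O[Si](C)(C)C(C)(C)C)cc1 | intermediate (not isolated)
28 | 4-(tert-butyldimethylsilyloxy)benzoic acid | CC(C)(C)[Si](C)(C)Oc1ccc(C(=O)O)cc1 | intermediate
29 | (1R,4R,5S,6S)-4-(tert-butyldimethylsilyloxy)dauc-8-en-6-yl 4-(tert-butyldimethylsilyloxy)benzoate | CC(C)[C@]1(O[Si](C)(C)C(C)(C)C)CC[C@]2(C)CC=C(C)C[C@H](OC(=O)c3ccc(O[Si](C)(C)C(C)(C)C)cc3)[C@H]21 | intermediate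
30 | (1R,4R,5S,6S,8R,9S)-8α,9α-epoxide of 29 | CC(C)[C@]1(O[Si](C)(C)C(C)(C)C)CC[C@]2(C)C[C@@H]3O[C@]3(C)C[C@H](OC(=O)c4ccc(O[Si](C)(C)C(C)(C)C)cc4)[C@H]21 | intermediate
31 | (1R,4R,5S,6S,8S,9S)-4-(tert-butyldimethylsilyloxy)-8,9-dihydroxydaucan-6-yl 4-(tert-butyldimethylsilyloxy)benzoate | CC(C)[C@]1(O[Si](C)(C)C(C)(C)C)CC[C@]2(C)C[C@H](O)[C@@](C)(O)C[C@H](OC(=O)c3ccc(O[Si](C)(C)C(C)(C)C)cc3)[C@H]21 | intermediate
32 | (3R,3aS,4S,6S,7S,8aR)-3,6,7-trihydroxy-3-isopropyl-6,8a-dimethyldecahydroazulen-4-yl 4-hydroxybenzoate | CC(C)[C@]1(O)CC[C@]2(C)C[C@H](O)[C@@](C)(O)C[C@H](OC(=O)c3ccc(O)cc3)[C@H]21 | target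

Total step count: 18. Longest linear sequence: 13 steps (steps 1–4 or steps 5–8, then steps 9–13 and 15–18).

Steps most likely to fail

Step 11. The carbene may be lost to ring contraction by Wolff rearrangement or to migration of an alkyl group from C1. Hydride abstraction from C4 followed by silyl transfer may also replace C–C bond formation. Equilibration at the crowded C5 may stall, or it may trigger β-elimination of the C4 silyloxy group. The fallback closes the same C4–C5 bond with reversed roles, C5 as nucleophile and C4 as a ketone. It sets out from 16. Bromination of its lithium enolate 17 with NBS at −78 °C should give the C5 bromo ketone F1. Aqueous HF in MeCN should free the side-chain alcohol to give the bromo hydroxy ketone F2. Dess–Martin periodinane should oxidise this to the bromo diketone F3. SmI2 in THF at −78 °C should then effect an intramolecular samarium Reformatsky reaction to the trans-fused ketol F4, the chelate of trivalent samarium between O6 and O4 placing O4 on the side of C6. Silylation with TBSOTf and 2,6-lutidine comes back to the route at 22. C4 is then set by substrate control rather than by retention.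

Step 12. Deprotonation may occur at the C8 methyl group, which would place the alkene exocyclic, or at C5, which would open the way to elimination. The double bond may also slip back into conjugation during quench and work-up. The fallback separates enolisation from protonation and sets out from 22. Soft enolisation with TMSOTf and Et3N in CH2Cl2 under equilibrating conditions should give the endocyclic, more substituted trimethylsilyl dienol ether F5, an isolable neutral compound that can be checked for regiochemistry. MeLi in Et2O at 0 °C should release the lithium dienolate F6 regiospecifically. Inverse quench into AcOH/THF at −78 °C comes back to the route at 24.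

Step 13. Protonation at C6 may show poor facial selectivity, and amine-induced reconjugation before electron transfer may lead to over-reduction. The fallback replaces thermodynamic control by intramolecular hydride delivery and sets out from 24. HF·pyridine in THF should remove the tertiary silyl group to give the ketol F7. Evans–Saksena reduction with Me4NBH(OAc)3 in MeCN/AcOH at −20 °C should bind boron to the β-oriented O4 and deliver hydride to the β face of C6, giving the 4β,6α-diol jaeschkeanadiol F8. Steglich esterification with 28 should acylate only the secondary O6 to give the C4-hydroxy ester F9. Silylation of O4 with TBSOTf and 2,6-lutidine comes back to the route at 29.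

Further compounds
F1 | step 11 | (6S)-7-bromo-6-[(3R)-3-(tert-butyldimethylsilyloxy)-4-methylpentyl]-3,6-dimethylcyclohept-2-en-1-one (C7 epimers) | CC(C)[C@H](O[Si](C)(C)C(C)(C)C)CC[C@]1(C)CCC(C)=CC(=O)C1Br
F2 | step 11 | (6S)-7-bromo-6-[(3R)-3-hydroxy-4-methylpentyl]-3,6-dimethylcyclohept-2-en-1-one (C7 epimers) | CC(C)[C@H](O)CC[C@]1(C)CCC(C)=CC(=O)C1Br
F3 | step 11 | (6S)-7-bromo-3,6-dimethyl-6-(4-methyl-3-oxopentyl)cyclohept-2-en-1-one (C7 epimers) | CC(C)C(=O)CC[C@]1(C)CCC(C)=CC(=O)C1Br
F4 | step 11 | (3R,3aR,8aS)-3-hydroxy-3-isopropyl-6,8a-dimethyl-2,3,3a,7,8,8a-hexahydroazulen-4(1H)-one | CC(C)[C@]1(O)CC[C@]2(C)CCC(C)=CC(=O)[C@H]21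
F5 | step 12 | C6-O-trimethylsilyl C6=C7–C8=C9 dienol ether of 22 | CC(C)[C@]1(O[Si](C)(C)C(C)(C)C)CC[C@]2(C)CC=C(C)C=C(O[Si](C)(C)C)[C@H]21
F6 | step 12 | lithium C6=C7–C8=C9 dienolate of 22 | CC(C)[C@]1(O[Si](C)(C)C(C)(C)C)CC[C@]2(C)CC=C(C)C=C([O-])[C@H]21.[Li+]
F7 | step 13 | (3R,3aR,8aR)-3-hydroxy-3-isopropyl-6,8a-dimethyl-2,3,3a,5,8,8a-hexahydroazulen-4(1H)-one | CC(C)[C@]1(O)CC[C@]2(C)CC=C(C)CC(=O)[C@H]21
F8 | step 13 | (3R,3aS,4S,8aR)-3-isopropyl-6,8a-dimethyl-1,2,3,3a,4,5,8,8a-octahydroazulene-3,4-diol (jaeschkeanadiol) | CC(C)[C@]1(O)CC[C@]2(C)CC=C(C)C[C@H](O)[C@H]21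
F9 | step 13 | (1R,4R,5S,6S)-4-hydroxydauc-8-en-6-yl 4-(tert-butyldimethylsilyloxy)benzoate | CC(C)[C@]1(O)CC[C@]2(C)CC=C(C)C[C@H](OC(=O)c3ccc(O[Si](C)(C)C(C)(C)C)cc3)[C@H]21
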